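**Strategy**

1. Numbering used throughout (daucane): C1 is the quaternary ring-fusion carbon with the angular methyl, C2 and C3 the cyclopentane methylenes, C4 the carbinol carbon (OH, isopropyl), C5 the ring-fusion CH, C6 the ester-bearing carbon, C7=C8 the ring alkene (methyl on C8), C9 and C10 the remaining methylenes; ring A is the cyclopentane C1–C5, ring B the cycloheptene C1, C5–C10.
2. Enabling feature: the C4 hydroxyl is beta to the C6 oxygen across the fusion carbon C5, so once C6 is a ketone ring A is a beta-hydroxy ketone that opens at C4–C5 to leave an intact seven-membered enone (ring B), with C5 enolizable and therefore correctable.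
3. Retrosynthetic cuts, in order: the C6–O acyl bond of the aryl ester; the C6–H bond (back to the enone); C4–C5 (aldol); C1–C2 (conjugate addition of a masked 4-methyl-3-oxopentyl chain to an achiral cross-conjugated cycloheptadienone); one ring carbon of ring B (back to a cyclohexenone).
4. Forward: 3-methylcyclohexenone is methylated and enlarged by one carbon to 3,6-dimethylcyclohepta-2,6-dienone (ring B first), the C2–C4 chain is joined at C1, ring A is closed by the aldol, and reduction, acylation and phenol release finish.
5. Stereochemistry: C1 comes from a ligand-controlled copper-catalysed conjugate addition; C4 and C5 from thermodynamic control in the equilibrating aldol, relative to C1; C6 from hydride delivered intramolecularly from the C4 oxygen.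

Key step: step 12

Assumption: the sense of induction of the chiral ligand on this dienone cannot be predicted with certainty, so the ligand enantiomer (both are accessible from leucinol) would be fixed by a test reaction so that the (S)-configured quaternary carbon results.

**Route**

Step 1
Reactants: 1 3-methylcyclohex-2-en-1-one; 2 iodomethane
Product: 4 3,6-dimethylcyclohex-2-en-1-one (racemic), via lithium dienolate 3 (not isolated)
Conditions: LiN(i-Pr)2 (1.05 equiv), THF, −78 °C; then MeI, −78 → 0 °C
Reagents that add atoms: none
Why: Kinetic deprotonation of an enone by the amide base occurs at the alpha-prime carbon, and the cross-conjugated lithium dienolate is C-methylated there (kinetic enolate alkylation); the new stereocentre forms racemic and is removed in step 2.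

Step 2
Reactants: 4 3,6-dimethylcyclohex-2-en-1-one
Product: 6 1,4-dimethyl-2-(trimethylsilyloxy)cyclohexa-1,3-diene, via lithium dienolate 5 (not isolated)
Conditions: LiN(i-Pr)2 (1.1 equiv), THF, −78 °C; Me3SiCl, −78 → 0 °C; non-aqueous work-up, distillation
Reagents that add atoms: chlorotrimethylsilane, C[Si](C)(C)Cl
Why: A second kinetic alpha-prime deprotonation, now at the C6 methine, followed by O-silylation (silyl enol ether formation) should give the 2-silyloxy-1,3-diene and erase the C6 stereocentre.

Step 3
Reactants: 6 1,4-dimethyl-2-(trimethylsilyloxy)cyclohexa-1,3-diene; 7 diiodomethane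
Product: 8 3,6-dimethyl-1-(trimethylsilyloxy)bicyclo[4.1.0]hept-2-ene (racemic, cis-fused)
Conditions: Et2Zn (1.5 equiv), CH2I2 (1.5 equiv), Et2O, 0 → 20 °C; pyridine, then aq. NH4Cl
Reagents that add atoms: none
Why: In this Furukawa-modified Simmons–Smith cyclopropanation the electrophilic carbenoid EtZnCH2I should add to the electron-rich silyl enol ether double bond rather than to the unactivated trisubstituted alkene, and the cis fusion is the only one geometrically possible.

Step 4
Reactants: 8 3,6-dimethyl-1-(trimethylsilyloxy)bicyclo[4.1.0]hept-2-ene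
Product: 9 6-chloro-3,6-dimethylcyclohept-2-en-1-one (racemic)
Conditions: FeCl3 (2.2 equiv), DMF, 0 → 20 °C
Reagents that add atoms: iron trichloride, Cl[Fe](Cl)Cl
Why: In this Ito–Saegusa ring enlargement trivalent iron desilylates and oxidises the cyclopropanol, the internal cyclopropane bond cleaves to the ring-expanded tertiary beta-keto radical, and that radical takes chlorine from a second FeCl3.

Step 5
Reactants: 9 6-chloro-3,6-dimethylcyclohept-2-en-1-one
Product: 10 3,6-dimethylcyclohepta-2,6-dien-1-one (achiral)
Conditions: NaOAc (5 equiv), MeOH, reflux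
Reagents that add atoms: none
Why: Acetate-mediated E1cB dehydrochlorination of the beta-chloro ketone through the enolate next to the C–Cl carbon should give the conjugated cross-conjugated dienone.

Step 6
Reactants: 11 methyl 2-methylpropanoate; 12 ethylmagnesium bromide
Product: 14 1-isopropylcyclopropan-1-ol, via bromomagnesium cyclopropanolate 13 (not isolated)
Conditions: EtMgBr (2.4 equiv), Ti(OiPr)4 (0.2 equiv), Et2O, 0 → 20 °C; cold dilute H2SO4
Reagents that add atoms: none
Why: In the Kulinkovich cyclopropanation the titanacyclopropane formed from EtMgBr and Ti(OiPr)4 adds twice to the ester carbonyl as a 1,2-dicarbanion equivalent, and further Grignard reagent returns titanium to the cycle.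

Step 7
Reactants: 14 1-isopropylcyclopropan-1-ol
Product: 15 1-bromo-4-methylpentan-3-one
Conditions: N-bromosuccinimide (1.05 equiv), CH2Cl2, 0 → 20 °C, dark
Reagents that add atoms: N-bromosuccinimide, BrN1C(=O)CCC1=O
Why: Electrophilic ring opening of the cyclopropanol by the bromonium donor (homoenolate-type cleavage of a C1–C2 bond) should give the beta-bromo ketone under neutral conditions that do not eliminate HBr.

Step 8
Reactants: 15 1-bromo-4-methylpentan-3-one
Product: 16 2-(2-bromoethyl)-2-isopropyl-1,3-dioxolane
Conditions: Me3SiOCH2CH2OSiMe3 (1.5 equiv), Me3SiOTf (5 mol %), CH2Cl2, −78 → −20 °C; pyridine quench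
Reagents that add atoms: 1,2-bis(trimethylsilyloxy)ethane, C[Si](C)(C)OCCO[Si](C)(C)C
Why: Noyori ketalization is aprotic and runs at low temperature, so the hindered ketone should be masked without E1cB loss of HBr to the vinyl ketone.

Step 9
Reactants: 16 2-(2-bromoethyl)-2-isopropyl-1,3-dioxolane
Product: 17 [2-(2-isopropyl-1,3-dioxolan-2-yl)ethyl]magnesium bromide (titrated solution, used at once)
Conditions: Mg turnings (1.5 equiv, I2 crystal), Et2O, 20–30 °C
Reagents that add atoms: magnesium, [Mg]
Why: Oxidative insertion of magnesium into the primary C–Br bond (Grignard formation) should give a gamma-ketal organomagnesium reagent, a masked ketone homoenolate that is stable below about 30 °C.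

Step 10
Reactants: 10 3,6-dimethylcyclohepta-2,6-dien-1-one; 17 [2-(2-isopropyl-1,3-dioxolan-2-yl)ethyl]magnesium bromide
Product: 19 (S)-6-[2-(2-isopropyl-1,3-dioxolan-2-yl)ethyl]-3,6-dimethylcyclohept-2-en-1-one, via bromomagnesium dienolate 18 (not isolated)
Conditions: Cu(OTf)2 (3 mol %), chiral N-mesityl N′-(1-hydroxy-4-methylpentan-2-yl)imidazolinium hexafluorophosphate (4 mol %), 17 (1.3 equiv), Et2O, −30 → 0 °C, slow addition of 10; aq. NH4Cl
Reagents that add atoms: none
Why: Copper-catalysed enantioselective conjugate addition of a Grignard reagent to a beta-methyl cyclic enone under chiral NHC control creates the quaternary C1; the two enone halves of 10 are interchanged by its twofold axis, so one face-selective catalyst gives the same enantiomer at either beta-carbon, and the magnesium dienolate formed resists a second addition until work-up.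

Step 11
Reactants: 19 (S)-6-[2-(2-isopropyl-1,3-dioxolan-2-yl)ethyl]-3,6-dimethylcyclohept-2-en-1-one
Product: 20 (S)-3,6-dimethyl-6-(4-methyl-3-oxopentyl)cyclohept-2-en-1-one
Conditions: 1 M aq. HCl, THF, 20 °C
Reagents that add atoms: water, O
Why: Acid-catalysed ketal hydrolysis should release the isopropyl ketone, and at room temperature with short contact neither the enone nor the quaternary centre is affected and no acid-promoted aldol condensation is expected.

Step 12
Reactants: 20 (S)-3,6-dimethyl-6-(4-methyl-3-oxopentyl)cyclohept-2-en-1-one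
Product: 21 (1S,4R,5R)-4-hydroxydauc-7-en-6-one (trans-fused ketol; angular methyl and C4–OH on one face, H5 and isopropyl on the other)
Conditions: KOt-Bu (0.2 equiv), t-BuOH–THF (1:1), 0 → 20 °C; pH 7 phosphate buffer
Reagents that add atoms: none
Why: Catalytic tert-butoxide removes a proton from C5, the only alpha-prime position of the enone, and the cross-conjugated dienolate adds to the C4 isopropyl ketone to form the C4–C5 bond as a tertiary aldolate, the closest known reaction type being the thermodynamically controlled intramolecular ketone–ketone aldol addition of a 1,6-diketone to a 2-acylcyclopentanol. Ring A (C1–C5) closes in the 5-(enolexo)-exo-trig mode onto the intact seven-membered enone ring B. C5 is set relative to the fixed quaternary C1 by equilibration through enolization toward the trans 5-7 fusion, which is expected to be the more stable fusion when the ketone lies in the seven-membered ring next to the junction. C4 is set by retro-aldol and re-addition toward the isomer whose hydroxyl is cis to the C6 carbonyl (intramolecular hydrogen bond) and whose larger isopropyl group is trans to C6 and to the angular methyl. The step needs diastereocontrol at C4 and C5 and regiocontrol among enolates: closures from the C3 enolate onto C6 or C8 would give bridged bicyclo[4.2.1] or bicyclo[3.2.2] skeletons at the cost of enone conjugation or added strain, so reversible addition should drain them to 21, while C1 cannot epimerize. Low temperature, catalytic base and a buffered quench are chosen to keep the tertiary aldol from E1cB dehydration.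

Step 13
Reactants: 21 (1S,4R,5R)-4-hydroxydauc-7-en-6-one
Product: 22 (1S,4R,5S,6S)-dauc-7-ene-4,6-diol (C6–OH cis to H5, trans to the angular methyl)
Conditions: Me4NBH(OAc)3 (5 equiv), MeCN–AcOH (1:1), −30 → 0 °C; aq. potassium sodium tartrate
Reagents that add atoms: none
Why: In this Evans–Saksena hydroxyl-directed reduction the tertiary C4 hydroxyl exchanges onto boron and the alkoxyborohydride delivers hydride through a six-membered transition state to the C6 carbonyl face syn to the C4 oxygen (the face the angular methyl otherwise shields), which places the C6 oxygen cis to H5, while the reagent is too weak for undirected or conjugate reduction of the enone.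

Step 14
Reactants: 22 (1S,4R,5S,6S)-dauc-7-ene-4,6-diol; 23 4-acetoxybenzoic acid
Product: 24 (1S,4R,5S,6S)-4-hydroxydauc-7-en-6-yl 4-acetoxybenzoate
Conditions: DCC (1.5 equiv), DMAP (0.2 equiv), CH2Cl2, 0 → 20 °C
Reagents that add atoms: none
Why: In this Steglich esterification the N-acylpyridinium formed with DMAP should acylate the secondary allylic C6 hydroxyl only, the tertiary C4 hydroxyl being too hindered, and the phenol is carried as its acetate so that the acid cannot oligomerise.

Step 15
Reactants: 24 (1S,4R,5S,6S)-4-hydroxydauc-7-en-6-yl 4-acetoxybenzoate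
Product: 25 (1S,4R,5S,6S)-4-hydroxydauc-7-en-6-yl 4-hydroxybenzoate, i.e. (3R,3aS,4S,8aS)-3-hydroxy-6,8a-dimethyl-3-(propan-2-yl)-1,2,3,3a,4,7,8,8a-octahydroazulen-4-yl 4-hydroxybenzoate (CNP0323098.1)
Conditions: pyrrolidine (3 equiv), CH2Cl2, 0 → 20 °C
Reagents that add atoms: none
Why: Aminolysis of the aryl acetate is far faster than attack on the hindered alkyl benzoate because phenoxide is the better leaving group, so only the phenolic acetate should be cleaved and no stereocentre is touched.

**Compound list**

1 | 3-methylcyclohex-2-en-1-one | CC1=CC(=O)CCC1 | starting material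
2 | iodomethane | CI | starting material
3 | lithium 5-methylcyclohexa-1,5-dien-1-olate (kinetic dienolate of 1) | CC1=CC(O[Li])=CCC1 | intermediate
4 | 3,6-dimethylcyclohex-2-en-1-one (racemic) | CC1=CC(=O)C(C)CC1 | intermediate
5 | lithium 2,5-dimethylcyclohexa-1,5-dien-1-olate (kinetic dienolate of 4) | CC1=CC(O[Li])=C(C)CC1 | intermediate
6 | 1,4-dimethyl-2-(trimethylsilyloxy)cyclohexa-1,3-diene | CC1=CC(O[Si](C)(C)C)=C(C)CC1 | intermediate
7 | diiodomethane | ICI | starting material
8 | 3,6-dimethyl-1-(trimethylsilyloxy)bicyclo[4.1.0]hept-2-ene (racemic, cis-fused; one enantiomer drawn) | CC1=C[C@]2(O[Si](C)(C)C)C[C@]2(C)CC1 | intermediate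
9 | 6-chloro-3,6-dimethylcyclohept-2-en-1-one (racemic) | CC1=CC(=O)CC(C)(Cl)CC1 | intermediate
10 | 3,6-dimethylcyclohepta-2,6-dien-1-one | CC1=CC(=O)C=C(C)CC1 | intermediate
11 | methyl 2-methylpropanoate (methyl isobutyrate) | COC(=O)C(C)C | starting material
12 | ethylmagnesium bromide | CC[Mg]Br | starting material
13 | bromomagnesium 1-isopropylcyclopropan-1-olate | CC(C)C1(O[Mg]Br)CC1 | intermediate
14 | 1-isopropylcyclopropan-1-ol | CC(C)C1(O)CC1 | intermediate
15 | 1-bromo-4-methylpentan-3-one | CC(C)C(=O)CCBr | intermediate
16 | 2-(2-bromoethyl)-2-isopropyl-1,3-dioxolane | CC(C)C1(CCBr)OCCO1 | intermediate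
17 | [2-(2-isopropyl-1,3-dioxolan-2-yl)ethyl]magnesium bromide | CC(C)C1(CC[Mg]Br)OCCO1 | intermediate
18 | bromomagnesium (S)-3-[2-(2-isopropyl-1,3-dioxolan-2-yl)ethyl]-3,6-dimethylcyclohepta-1,6-dien-1-olate | CC1=CC(O[Mg]Br)=C[C@@](C)(CC1)CCC2(OCCO2)C(C)C | intermediate
19 | (S)-6-[2-(2-isopropyl-1,3-dioxolan-2-yl)ethyl]-3,6-dimethylcyclohept-2-en-1-one | CC1=CC(=O)C[C@@](C)(CC1)CCC2(OCCO2)C(C)C | intermediate
20 | (S)-3,6-dimethyl-6-(4-methyl-3-oxopentyl)cyclohept-2-en-1-one | CC1=CC(=O)C[C@@](C)(CC1)CCC(=O)C(C)C | intermediate
21 | (1S,4R,5R)-4-hydroxydauc-7-en-6-one, i.e. (3R,3aR,8aS)-3-hydroxy-6,8a-dimethyl-3-(propan-2-yl)-2,3,3a,7,8,8a-hexahydroazulen-4(1H)-one, trans-fused | CC1=CC(=O)[C@@H]2[C@@](C)(CC1)CC[C@@]2(O)C(C)C | intermediate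
22 | (1S,4R,5S,6S)-dauc-7-ene-4,6-diol | CC1=C[C@H](O)[C@@H]2[C@@](C)(CC1)CC[C@@]2(O)C(C)C | intermediate
23 | 4-acetoxybenzoic acid | CC(=O)Oc1ccc(cc1)C(O)=O | starting material
24 | (1S,4R,5S,6S)-4-hydroxydauc-7-en-6-yl 4-acetoxybenzoate | CC1=C[C@H](OC(=O)c2ccc(OC(C)=O)cc2)[C@@H]2[C@@](C)(CC1)CC[C@@]2(O)C(C)C | intermediate
25 | (1S,4R,5S,6S)-4-hydroxydauc-7-en-6-yl 4-hydroxybenzoate (CNP0323098.1) | CC1=C[C@H](OC(=O)c2ccc(O)cc2)[C@@H]2[C@@](C)(CC1)CC[C@@]2(O)C(C)C | target

**Step count and risks**

Total steps: 15. Longest linear sequence: 11 steps (steps 1–5, then 10–15); the side-chain branch (steps 6–9) joins at step 10.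

Steps most likely to fail:

1. Step 12 (aldol). The equilibration may rest on the open diketone or on a cis-fused isomer, enolization of the side-chain ketone may divert material into bridged adducts, or the tertiary aldol may dehydrate. The fallback generates the C5 enolate regiospecifically and irreversibly instead of by equilibrating base. It sets out from 19: kinetic alpha-prime deprotonation and silylation (LiN(i-Pr)2, Me3SiCl, THF, −78 °C) would give the trimethylsilyl dienol ether of 19, trimethyl{[(S)-3-[2-(2-isopropyl-1,3-dioxolan-2-yl)ethyl]-3,6-dimethylcyclohepta-1,6-dien-1-yl]oxy}silane F1. N-Bromosuccinimide (THF, −78 °C) would convert it into the alpha-prime bromo enone (6S)-7-bromo-6-[2-(2-isopropyl-1,3-dioxolan-2-yl)ethyl]-3,6-dimethylcyclohept-2-en-1-one F2, and aqueous HCl in THF would remove the ketal to give (6S)-7-bromo-3,6-dimethyl-6-(4-methyl-3-oxopentyl)cyclohept-2-en-1-one F3. SmI2 (2.2 equiv, THF, −78 °C) would then reduce the C–Br bond to the trivalent samarium enolate, which closes onto the isopropyl ketone in an intramolecular Reformatsky-type aldol through a chelated transition state and is held as the chelated aldolate until the quench. The route is rejoined at 21; C5, being alpha to the ketone, would remain correctable by brief base treatment.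

2. Step 10 (conjugate addition). The catalyst may show low reactivity or poor face discrimination toward the cross-conjugated dienone, or 1,2-addition may compete. The fallback sets the quaternary centre on a simple beta-methyl cycloheptenone, the established substrate class, and builds the second unsaturation afterwards. It sets out from 17, which would be added under the same Cu(OTf)2/NHC catalysis to purchasable 3-methylcyclohept-2-en-1-one F4 to give (S)-3-[2-(2-isopropyl-1,3-dioxolan-2-yl)ethyl]-3-methylcycloheptan-1-one F5. Kinetic enolization away from the quaternary carbon (LiN(i-Pr)2, Me3SiCl, −78 °C) would give the silyl enol ether trimethyl{[(S)-6-[2-(2-isopropyl-1,3-dioxolan-2-yl)ethyl]-6-methylcyclohept-1-en-1-yl]oxy}silane F6, and Saegusa–Ito oxidation (Pd(OAc)2, MeCN) the enone (S)-6-[2-(2-isopropyl-1,3-dioxolan-2-yl)ethyl]-6-methylcyclohept-2-en-1-one F7. Conjugate addition of Me2CuLi with Me3SiCl trapping would give trimethyl{[(6S)-6-[2-(2-isopropyl-1,3-dioxolan-2-yl)ethyl]-3,6-dimethylcyclohept-1-en-1-yl]oxy}silane F8 (both epimers at the new methyl carbon serve), and a second Saegusa–Ito oxidation rejoins the route at 19.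

3. Step 13 (directed reduction). The hindered tertiary hydroxyl may fail to bind boron, so that reduction stalls or hydride attacks from outside with poor or reversed facial selectivity. The fallback accepts external attack and corrects C6 in the ester-forming step. It sets out from 21: Luche reduction (NaBH4, CeCl3·7H2O, MeOH, −78 °C) is expected to approach anti to the angular methyl and give (1S,4R,5S,6R)-dauc-7-ene-4,6-diol F9. Mitsunobu esterification with 23 (PPh3, diisopropyl azodicarboxylate, toluene, 0 °C) would then install the aryl ester with inversion at C6 and rejoin the route at 24.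

**Further compounds**

F1 | step 12 | trimethyl{[(S)-3-[2-(2-isopropyl-1,3-dioxolan-2-yl)ethyl]-3,6-dimethylcyclohepta-1,6-dien-1-yl]oxy}silane | CC1=CC(O[Si](C)(C)C)=C[C@@](C)(CC1)CCC2(OCCO2)C(C)C
F2 | step 12 | (6S)-7-bromo-6-[2-(2-isopropyl-1,3-dioxolan-2-yl)ethyl]-3,6-dimethylcyclohept-2-en-1-one (C7 epimers) | CC1=CC(=O)C(Br)[C@@](C)(CC1)CCC2(OCCO2)C(C)C
F3 | step 12 | (6S)-7-bromo-3,6-dimethyl-6-(4-methyl-3-oxopentyl)cyclohept-2-en-1-one (C7 epimers) | CC1=CC(=O)C(Br)[C@@](C)(CC1)CCC(=O)C(C)C
F4 | step 10 | 3-methylcyclohept-2-en-1-one | CC1=CC(=O)CCCC1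
F5 | step 10 | (S)-3-[2-(2-isopropyl-1,3-dioxolan-2-yl)ethyl]-3-methylcycloheptan-1-one | O=C1C[C@@](C)(CCCC1)CCC2(OCCO2)C(C)C
F6 | step 10 | trimethyl{[(S)-6-[2-(2-isopropyl-1,3-dioxolan-2-yl)ethyl]-6-methylcyclohept-1-en-1-yl]oxy}silane | C1C=C(O[Si](C)(C)C)C[C@@](C)(CC1)CCC2(OCCO2)C(C)C
F7 | step 10 | (S)-6-[2-(2-isopropyl-1,3-dioxolan-2-yl)ethyl]-6-methylcyclohept-2-en-1-one | C1=CC(=O)C[C@@](C)(CC1)CCC2(OCCO2)C(C)C
F8 | step 10 | trimethyl{[(6S)-6-[2-(2-isopropyl-1,3-dioxolan-2-yl)ethyl]-3,6-dimethylcyclohept-1-en-1-yl]oxy}silane (C3 epimers) | CC1C=C(O[Si](C)(C)C)C[C@@](C)(CC1)CCC2(OCCO2)C(C)C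
F9 | step 13 | (1S,4R,5S,6R)-dauc-7-ene-4,6-diol | CC1=C[C@@H](O)[C@@H]2[C@@](C)(CC1)CC[C@@]2(O)C(C)C
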